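## Analysis of the target

Bannamurpanisin is 5,7,8-trimethoxy-2-(3,4,5-trimethoxyphenyl)-4H-chromen-4-one (C21H22O8), a flavone. Benzo ring A (C4a, C5 to C8, C8a) is fused to the γ-pyranone ring C (O1, C2, C3, C4), and ring B (C1' to C6') sits on C2. There is no stereocentre, and the C2–C1' bond is not a stereogenic axis because ring B has no ortho substituent, so the whole problem is one of constitution. Ring A carries four oxygen atoms (O1 on C8a, methoxy on C8, C7 and C5) and one hydrogen (C6). The 5,6,7-trimethoxy isomer differs only in which of the two oxygen atoms ortho to C4a is the ring oxygen, and making this choice correctly is the hard part.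

The feature the route exploits: with C4 taken out, ring A is a 1,2,3,5-tetraoxygenated benzene with a mirror plane through C8 and C5, in which C4a and C6 are equivalent C–H positions. Ring B with C2 and C3 is then an arylacetylene that already has the oxidation level of the pyranone. Once C4 is attached to C4a, the two flanking oxygens differ: the one on C8a is buttressed by the C8 methoxy group, the one on C5 has only C6–H beside it.

Sensitive points are the C5 methoxy group (peri to C4=O) and the C4' methoxy group (flanked by two others), which Lewis acids cleave first. Ring A is easily oxidised, and the pyranone opens in hot alkali.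

## Retrosynthetic reasoning

**O1–C2.** Target 10 is cut at O1–C2, which opens ring C to the 2-hydroxyaryl β-amino enone 9. Forward, the hydroxyl on the future C8a adds to the amine-bearing carbon (the future C2) and the amine leaves. Only a six-membered ring can form this way, and no oxidant is needed because the carbon chain is already at the pyranone oxidation level.

**O–CH3 of the future O1.** 9 is traced back to the fully methylated enaminone 8. The forward reaction must remove one of the two methoxy groups ortho to the carbonyl group, namely the one flanked by a second methoxy group. The cut is placed here because it lets ring A travel as a symmetric tetramethyl ether; the two oxygens are told apart only at the one stage where they are different.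

**C2–N.** 8 comes from ynone 7 by conjugate addition of a secondary amine. The amine removes the electrophilic triple bond before the Lewis acid arrives and installs the leaving group for the ring closure.

**Both bonds of C4 (C4a–C4 and C4–C3).** 7 is cut on either side of its carbonyl carbon into arene 2, alkyne 3 and a one-carbon carbonyl unit. Forward, 2 is lithiated to 4, acylated to Weinreb amide 5, and 5 is attacked by acetylide 6. This is the key disconnection. C4 is the only skeletal carbon that belongs to neither aromatic building block, so cutting here gives two pieces of equal size. The symmetry of 2 means the arene can react at only one kind of position.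

**O–CH3 of the isolated methoxy group.** 2 is the methyl ether of the commercial phenol 1.

## Alternatives that were turned down

**Alternative 1:** the textbook disconnection, C2–C3 by aldol condensation and O1–C2 by oxidative closure.
- Forward: Friedel–Crafts acetylation of 2 with AlCl3, which also removes the buttressed methyl group, gives 1-(2-hydroxy-3,4,6-trimethoxyphenyl)ethan-1-one A1. Claisen–Schmidt condensation with 3,4,5-trimethoxybenzaldehyde A2 gives the 2'-hydroxychalcone A3. I2 in hot DMSO closes ring C by oxa-Michael addition and dehydrogenation.
- Turned down: A3 is two electrons below the flavone, so the last step needs a stoichiometric oxidant at high temperature with HI present. Under these conditions the electron-rich ring A (free C6–H between two methoxy groups) can be iodinated and the peri C5 methyl ether cleaved. The free phenol has to pass through a strongly basic aldol step in which the oxa-Michael closure of A3 is reversible. It takes three steps from 2 where the chosen route takes two, and it does not use the oxidation level an alkyne can bring.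

**Alternative 2:** O1–C2, C4a–C4 and C4–C3 formed together by carbonylative annulation of an ortho-iodophenol.
- Forward: 2-iodo-3,5,6-trimethoxyphenol A5, CO and alkyne 3 with PdCl2(PPh3)2 in Et2NH (oxidative addition, CO insertion, alkynylation, amine-mediated closure) would give 10 in one operation.
- Turned down: A5 has to come from 2,3,5-trimethoxyphenol A4, whose free hydroxyl sits at the end of the oxygen triad. Mono-demethylation of 2 is expected at the central methoxy group of the triad and gives the wrong phenol, so A4 needs a multi-step synthesis of its own. Iodination of A4 must then choose C6 (ortho to the hydroxyl) over C4 (para to it, between two methoxy groups), both doubly activated. The precursor costs more than the key step saves.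

**Alternative 3:** O1–C8a by dehydrogenative C–O cyclisation.
- Forward: Claisen condensation of 1-(2,4,5-trimethoxyphenyl)ethan-1-one A6 with methyl 3,4,5-trimethoxybenzoate A7 gives the 1,3-diketone A8. Anodic (or metal-mediated) oxidation would join the enol oxygen to the only ortho C–H of the 2,4,5-trimethoxyphenyl ring. This would be two steps with no demethylation.
- Turned down on mechanism:
  - In the arene radical cation, the C–H carbon C6' lies meta to the methoxy groups at C2' and C4' and carries little charge. The methoxy-bearing C2', para to the C5' methoxy group, is the electrophilic site. Ipso attack there would close the ring on the wrong side and expel the methoxy group meant to become the C5 substituent.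
  - In a metal-directed C–H oxygenation, either carbonyl oxygen of A8 can direct, and ring B offers two unhindered ortho C–H bonds against one on ring A.
  - The oxidants also attack the doubly activated C3 position.

Key step: step 2

Assumption (chemistry): of the two methoxy groups ortho to the carbonyl group of a 2,3,4,6-tetramethoxyphenyl ketone derivative, a chelating Lewis acid is taken to cleave the one at C2', which is buttressed by the C3' methoxy group, as in the AlCl3-mediated Friedel–Crafts acylation of 2.

## Route

Step 1
Reactants: 1 3,4,5-trimethoxyphenol
Product: 2 1,2,3,5-tetramethoxybenzene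
Conditions: MeI, K2CO3, acetone, reflux, N2
Reagents that add atoms: iodomethane (CI)
Why: Williamson ether synthesis: the potassium phenoxide of 1 attacks iodomethane at oxygen in an SN2 reaction. The product 2 has a mirror plane that makes its two ring C–H positions equivalent, on which step 2 relies.

Step 2
Reactants: 2 1,2,3,5-tetramethoxybenzene; 3 5-ethynyl-1,2,3-trimethoxybenzene
Product: 7 1-(2,3,4,6-tetramethoxyphenyl)-3-(3,4,5-trimethoxyphenyl)prop-2-yn-1-one, via (2,3,4,6-tetramethoxyphenyl)lithium 4 (not isolated), via N,2,3,4,6-pentamethoxy-N-methylbenzamide 5 (not isolated), via lithium (3,4,5-trimethoxyphenyl)ethynide 6 (not isolated)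
Conditions: 2, n-BuLi, THF, 0 °C to rt; cannulated into ClC(O)N(OMe)Me, THF, −78 to 0 °C; then 6 (from 3, n-BuLi, THF, −78 °C), −78 °C to rt; cold 1 M aq HCl
Reagents that add atoms: N-methoxy-N-methylcarbamoyl chloride (CON(C)C(Cl)=O)
Why: n-BuLi removes the proton of 2 that is flanked by two methoxy groups (cooperative ortho-direction); the two C–H positions of 2 are equivalent by symmetry, so only one aryllithium, 4, can form. 4 attacks the carbamoyl chloride by addition–elimination (chloride leaves) to give Weinreb amide 5, and acetylide 6 adds to 5 to give a lithium-chelated N-methoxy-N-methyl hemiaminal that cannot collapse before the quench, so neither organolithium adds twice. The acidic quench releases ynone 7 and holds the liberated N,O-dimethylhydroxylamine as its salt, so that it cannot add to the triple bond. The closest known reaction type is the one-flask synthesis of unsymmetrical ketones from two organolithium reagents and a carbonyl dication equivalent by way of a Weinreb amide. The step forms both bonds of C4 (C4a–C4 and C4–C3, numbering of 10) and brings all carbons of the skeleton together at the oxidation level of the pyranone. It closes no ring and creates no stereocentre; ring C is closed in step 3. The selectivity it needs is 1,2-addition at each stage, secured by the order of addition: the aryl nucleophile comes first and the acetylide last, so that no ynone or alkynyl amide meets a carbon nucleophile that could add in the conjugate sense.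

Step 3
Reactants: 7 1-(2,3,4,6-tetramethoxyphenyl)-3-(3,4,5-trimethoxyphenyl)prop-2-yn-1-one
Product: 10 5,7,8-trimethoxy-2-(3,4,5-trimethoxyphenyl)-4H-chromen-4-one (bannamurpanisin), via diethylamino enone 8 (not isolated), via hydroxyaryl diethylamino enone 9 (not isolated)
Conditions: Et2NH, EtOH, rt, then evaporation; BCl3, CH2Cl2, −78 to 0 °C; MeOH, 0 to 50 °C; aqueous work-up
Reagents that add atoms: none
Why: Conjugate addition of the secondary amine to 7 gives vinylogous amide 8, which removes the electrophilic triple bond, so that BCl3 cannot trigger attack of either methoxy oxygen on the alkyne and a 5-exo closure to an aurone is excluded. BCl3 then binds the carbonyl oxygen and removes, by chelation-assisted SN2 attack of chloride on methyl, the ortho methoxy group that is buttressed by its methoxy neighbour (the C8a oxygen of 10); this preference is expected by analogy with Lewis-acid cleavage of 2,3,4,6-tetramethoxyphenyl ketones and with the lability of the C5 methyl ether of 5,6,7-trimethoxyflavones compared with that of 5,7-dimethoxyflavones. Methanolysis frees phenol 9 and HCl, and the hydroxyl adds to the iminium carbon of the protonated enaminone and expels diethylamine (6-endo-trig addition–elimination, the usual closure of 2-hydroxyaryl enaminones to chromones).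

## Compound list

1 | 3,4,5-trimethoxyphenol | COc1cc(O)cc(OC)c1OC | starting material
2 | 1,2,3,5-tetramethoxybenzene | COc1cc(OC)c(OC)c(OC)c1 | intermediate
3 | 5-ethynyl-1,2,3-trimethoxybenzene | C#Cc1cc(OC)c(OC)c(OC)c1 | starting material
4 | (2,3,4,6-tetramethoxyphenyl)lithium | [Li]c1c(OC)cc(OC)c(OC)c1OC | intermediate (not isolated)
5 | N,2,3,4,6-pentamethoxy-N-methylbenzamide | CON(C)C(=O)c1c(OC)cc(OC)c(OC)c1OC | intermediate (not isolated)
6 | lithium (3,4,5-trimethoxyphenyl)ethynide | [Li]C#Cc1cc(OC)c(OC)c(OC)c1 | intermediate (not isolated)
7 | 1-(2,3,4,6-tetramethoxyphenyl)-3-(3,4,5-trimethoxyphenyl)prop-2-yn-1-one | COc1cc(C#CC(=O)c2c(OC)cc(OC)c(OC)c2OC)cc(OC)c1OC | intermediate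
8 | (E)-3-(diethylamino)-1-(2,3,4,6-tetramethoxyphenyl)-3-(3,4,5-trimethoxyphenyl)prop-2-en-1-one (geometry expected, of no consequence) | CCN(CC)/C(=C/C(=O)c1c(OC)cc(OC)c(OC)c1OC)c1cc(OC)c(OC)c(OC)c1 | intermediate (not isolated)
9 | (E)-3-(diethylamino)-1-(2-hydroxy-3,4,6-trimethoxyphenyl)-3-(3,4,5-trimethoxyphenyl)prop-2-en-1-one (held as its dichloroboron chelate until methanolysis) | CCN(CC)/C(=C/C(=O)c1c(O)c(OC)c(OC)cc1OC)c1cc(OC)c(OC)c(OC)c1 | intermediate (not isolated)
10 | 5,7,8-trimethoxy-2-(3,4,5-trimethoxyphenyl)-4H-chromen-4-one (bannamurpanisin) | COc1cc(-c2cc(=O)c3c(OC)cc(OC)c(OC)c3o2)cc(OC)c1OC | target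

## Step count and least certain steps

Total step count: 3. Longest linear sequence: 3 (1 → 2 → 7 → 10); alkyne 3 is bought.

**Step 2 (key step).** The most likely failure is slow addition of acetylide 6 to amide 5, whose carbonyl group is twisted out of conjugation and shielded by two ortho methoxy groups, so that 5 survives to the quench. Second to this is conjugate addition of N,O-dimethylhydroxylamine to the ynone if the quench is not acidic enough. The fallback sets out from 2 and comes back at 7, and it replaces nucleophilic addition to a shielded amide by a palladium-catalysed three-component carbonylation. Electrophilic iodination of 2 (N-iodosuccinimide, MeCN, rt; again only one position by symmetry) should give 2-iodo-1,3,4,5-tetramethoxybenzene F1. F1, CO (balloon to 5 bar) and alkyne 3 with PdCl2(PPh3)2 and Et3N in THF at 50 °C should give 7 by carbonylative Sonogashira coupling (oxidative addition to zerovalent palladium, CO insertion, alkynylation of the aroyl palladium species, reductive elimination). The C4–C3 bond is then made at the metal and not at a hindered carbonyl group.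

**Step 3.** The most likely failure is loss of site selectivity in the ether cleavage. Cleavage at the unbuttressed ortho methoxy group would lead, after closure, to the 5,6,7 constitution. Cleavage of both ortho groups, or of the C4' methoxy group of ring B through bidentate binding of BCl3 to neighbouring oxygens, is also possible. The fallback sets out from 2 and comes back at 10. It fixes the ring-A constitution on ring A alone, before ring B is present, by the Friedel–Crafts acetylation taken as precedent in the assumption. Acetyl chloride and AlCl3 in Et2O acetylate 2 and remove the buttressed methyl group in the same operation, giving 1-(2-hydroxy-3,4,6-trimethoxyphenyl)ethan-1-one F2. O-Acylation with 3,4,5-trimethoxybenzoyl chloride in pyridine gives 2-acetyl-3,5,6-trimethoxyphenyl 3,4,5-trimethoxybenzoate F3. KOH in pyridine at 50 °C induces the Baker–Venkataraman acyl shift to 1-(2-hydroxy-3,4,6-trimethoxyphenyl)-3-(3,4,5-trimethoxyphenyl)propane-1,3-dione F4. H2SO4 in AcOH at 100 °C closes ring C by cyclodehydration to 10.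

**Step 1.** This is the least uncertain step. What can go wrong is C-methylation of the ambident, phloroglucinol-like phenoxide and its autoxidation to quinoid material under basic conditions. The fallback sets out from 1 and comes back at 2 with no new compound (F0). It is a Mitsunobu etherification with methanol (PPh3, diisopropyl azodicarboxylate, THF, 0 °C to rt), a redox condensation in which the neutral phenol is alkylated by a methoxyphosphonium ion. No free phenoxide and no base are present, so neither C-alkylation nor autoxidation has a pathway.

## Further compounds

F0 | step 1 | none | none
F1 | step 2 | 2-iodo-1,3,4,5-tetramethoxybenzene | COc1cc(OC)c(OC)c(OC)c1I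
F2 | step 3 | 1-(2-hydroxy-3,4,6-trimethoxyphenyl)ethan-1-one | CC(=O)c1c(O)c(OC)c(OC)cc1OC
F3 | step 3 | 2-acetyl-3,5,6-trimethoxyphenyl 3,4,5-trimethoxybenzoate | CC(=O)c1c(OC)cc(OC)c(OC)c1OC(=O)c1cc(OC)c(OC)c(OC)c1
F4 | step 3 | 1-(2-hydroxy-3,4,6-trimethoxyphenyl)-3-(3,4,5-trimethoxyphenyl)propane-1,3-dione | COc1cc(C(=O)CC(=O)c2c(O)c(OC)c(OC)cc2OC)cc(OC)c1OC
A1 | alternative 1 | 1-(2-hydroxy-3,4,6-trimethoxyphenyl)ethan-1-one | CC(=O)c1c(O)c(OC)c(OC)cc1OC
A2 | alternative 1 | 3,4,5-trimethoxybenzaldehyde | COc1cc(C=O)cc(OC)c1OC
A3 | alternative 1 | (E)-1-(2-hydroxy-3,4,6-trimethoxyphenyl)-3-(3,4,5-trimethoxyphenyl)prop-2-en-1-one | COc1cc(/C=C/C(=O)c2c(O)c(OC)c(OC)cc2OC)cc(OC)c1OC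
A4 | alternative 2 | 2,3,5-trimethoxyphenol | COc1cc(O)c(OC)c(OC)c1
A5 | alternative 2 | 2-iodo-3,5,6-trimethoxyphenol | COc1cc(OC)c(OC)c(O)c1I
A6 | alternative 3 | 1-(2,4,5-trimethoxyphenyl)ethan-1-one | CC(=O)c1cc(OC)c(OC)cc1OC
A7 | alternative 3 | methyl 3,4,5-trimethoxybenzoate | COC(=O)c1cc(OC)c(OC)c(OC)c1
A8 | alternative 3 | 1-(2,4,5-trimethoxyphenyl)-3-(3,4,5-trimethoxyphenyl)propane-1,3-dione | COc1cc(C(=O)CC(=O)c2cc(OC)c(OC)cc2OC)cc(OC)c1OC
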